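**Retrosynthetic overview**

1. Labels: flavanone numbering; ring A (C4a–C8a), ring C (O1, C2, C3, C4), ring B (C1'–C6'), ring D (O1'', C2'', C3'', C4''; fused to ring B at C4'–C5').
2. Enabling feature: the only olefin of ring D, cis C3''=C4'', lies between aryl carbon C5' and the quaternary C2''(CH3)2 on O1''. Cutting it leaves a C5' vinyl group ortho to a C4' 1,1-dimethylallyl ether (a 1,7-diene), and the C8 prenyl olefin is likewise the cross-metathesis image of an allyl group.
3. Key disconnection: one metathesis operation closes ring D at C3''=C4'' and turns the C8 allyl group into prenyl; only MOM removal follows.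
4. The tetraene precursor comes from an enantioselective Hayashi–Miyaura 1,4-addition of a ring B arylboronic acid to an 8-allylchromone (rings A and C, allyl placed by Claisen rearrangement); this joins the two halves at C2 and sets 2S.
5. Ring order: ring C (step 4), C2–C1' union (step 10), ring D (step 11).

Key step: step 11

Remarks: MOM = methoxymethyl; H2IMes = 1,3-dimesitylimidazolidin-2-ylidene; (S)-MeO-F12-BIPHEP = (S)-2,2'-bis[bis(3,4,5-trifluorophenyl)phosphino]-6,6'-dimethoxy-1,1'-biphenyl. Assumption: the facial sense of this diphosphine in step 10 is assigned by analogy with cyclic enones; if a test run shows the opposite sense, the antipodal ligand is used.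

**Route**

Step 1
Reactants: 1 2',6'-dihydroxy-4'-methoxyacetophenone
Product: 2 1-[2-(allyloxy)-6-hydroxy-4-methoxyphenyl]ethan-1-one
Conditions: allyl bromide (1.05 equiv), K2CO3, acetone, 55 °C
Reagents that add atoms: allyl bromide C=CCBr
Why: Williamson etherification; after the first alkylation the remaining phenol is held in a hydrogen bond to the acetyl carbonyl, so one equivalent of allyl bromide should stop at the monoether.

Step 2
Reactants: 2 1-[2-(allyloxy)-6-hydroxy-4-methoxyphenyl]ethan-1-one
Product: 3 1-[2-(allyloxy)-4-methoxy-6-(methoxymethoxy)phenyl]ethan-1-one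
Conditions: NaH, DMF, 0 °C; MOMCl, 0 °C to rt
Reagents that add atoms: chloromethyl methyl ether COCCl
Why: O-alkylation of the sodium phenoxide (Williamson type) marks this oxygen as the future C5 oxygen and keeps it out of the later ring C closure.

Step 3
Reactants: 3 1-[2-(allyloxy)-4-methoxy-6-(methoxymethoxy)phenyl]ethan-1-one
Product: 5 1-[3-allyl-2-hydroxy-4-methoxy-6-(methoxymethoxy)phenyl]ethan-1-one, via Claisen dienone 4 (not isolated)
Conditions: PhNEt2, 195 °C, sealed tube, argon
Reagents that add atoms: none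
Why: Aromatic Claisen rearrangement ([3,3] shift, then enolisation of the dienone): the only free ortho position is C3, so the allyl group should land on the future C8 and the freed phenol is the future O1.

Step 4
Reactants: 5 1-[3-allyl-2-hydroxy-4-methoxy-6-(methoxymethoxy)phenyl]ethan-1-one
Product: 7 8-allyl-7-methoxy-5-(methoxymethoxy)-4H-chromen-4-one, via enaminone 6 (not isolated)
Conditions: Me2NCH(OMe)2, toluene, 95 °C; evaporate; then AcOH/CH2Cl2 (1:4), rt
Reagents that add atoms: N,N-dimethylformamide dimethyl acetal COC(OC)N(C)C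
Why: Enaminone chromone synthesis (condensation with the amide acetal, then acid-promoted intramolecular oxa-Michael addition and loss of dimethylamine); only the phenol next to the allyl group is free, so ring C should close in the 8-allyl sense, and the weak acid is expected to spare the MOM acetal.

Step 5
Reactants: 8 2-methylbut-3-en-2-ol
Product: 9 tert-butyl (2-methylbut-3-en-2-yl) carbonate
Conditions: n-BuLi, THF, 0 °C; Boc2O, 0 °C to rt
Reagents that add atoms: di-tert-butyl dicarbonate CC(C)(C)OC(=O)OC(=O)OC(C)(C)C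
Why: Acylation of the lithium alkoxide with Boc2O gives the mixed carbonate, the usual ionisable partner for Tsuji–Trost chemistry.

Step 6
Reactants: 10 5-bromo-2,4-dihydroxybenzaldehyde
Product: 11 5-bromo-2-hydroxy-4-(methoxymethoxy)benzaldehyde
Conditions: MOMCl (1.05 equiv), K2CO3, acetone, 0 °C to rt
Reagents that add atoms: chloromethyl methyl ether COCCl
Why: Selective Williamson-type protection; the C4 hydroxyl (para to the formyl group) is the more acidic one and is not tied up in the hydrogen bond that masks the C2 hydroxyl.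

Step 7
Reactants: 11 5-bromo-2-hydroxy-4-(methoxymethoxy)benzaldehyde; 9 tert-butyl (2-methylbut-3-en-2-yl) carbonate
Product: 12 5-bromo-4-(methoxymethoxy)-2-[(2-methylbut-3-en-2-yl)oxy]benzaldehyde
Conditions: 9 (1.5 equiv), Pd(PPh3)4 (3 mol%), THF, 0 °C
Reagents that add atoms: none
Why: Tsuji–Trost O-allylation: zerovalent palladium ionises 9 with loss of CO2, the tert-butoxide formed deprotonates the phenol, and the phenoxide should attack the more substituted terminus of [Pd(PPh3)2(η3-C5H9)]+ at low temperature to give the tertiary ether under kinetic control.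

Step 8
Reactants: 12 5-bromo-4-(methoxymethoxy)-2-[(2-methylbut-3-en-2-yl)oxy]benzaldehyde
Product: 13 1-bromo-2-(methoxymethoxy)-4-[(2-methylbut-3-en-2-yl)oxy]-5-vinylbenzene
Conditions: Ph3PCH3Br, KOtBu, THF, 0 °C to rt
Reagents that add atoms: methyltriphenylphosphonium bromide C[P+](c1ccccc1)(c1ccccc1)c1ccccc1.[Br-]
Why: Wittig methylenation with the non-stabilised ylide; the basic medium leaves the acid-sensitive tertiary allyl ether and the MOM group untouched.

Step 9
Reactants: 13 1-bromo-2-(methoxymethoxy)-4-[(2-methylbut-3-en-2-yl)oxy]-5-vinylbenzene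
Product: 16 [2-(methoxymethoxy)-4-[(2-methylbut-3-en-2-yl)oxy]-5-vinylphenyl]boronic acid, via aryllithium 14 (not isolated), via lithium triisopropoxyborate 15 (not isolated)
Conditions: B(OiPr)3 (1.5 equiv) present, then n-BuLi, THF/toluene, −78 °C; H2O (pH 7, NaH2PO4/Na2HPO4 buffer), 0 °C
Reagents that add atoms: triisopropyl borate CC(C)OB(OC(C)C)OC(C)C; water O
Why: Bromine–lithium exchange with in situ borate trapping (exchange and trapping should outrun addition of n-BuLi to the styrene) followed by neutral hydrolysis of the ate complex gives the boronic acid without exposing the MOM and tertiary allyl ethers to acid.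

Step 10
Reactants: 7 8-allyl-7-methoxy-5-(methoxymethoxy)-4H-chromen-4-one; 16 [2-(methoxymethoxy)-4-[(2-methylbut-3-en-2-yl)oxy]-5-vinylphenyl]boronic acid
Product: 17 (2S)-8-allyl-7-methoxy-5-(methoxymethoxy)-2-{2-(methoxymethoxy)-4-[(2-methylbut-3-en-2-yl)oxy]-5-vinylphenyl}chroman-4-one
Conditions: 16 (2 equiv), [RhCl(C2H4)2]2 (2.5 mol%), (S)-MeO-F12-BIPHEP (5.5 mol%), aq. KOH (10 mol%), toluene/H2O, 30 °C
Reagents that add atoms: none
Why: Hayashi–Miyaura asymmetric 1,4-addition to the chromone C2=C3 bond (transmetalation to Ar–Rh(diphosphine), enone insertion, protonation of the rhodium enolate by water); the C2 stereocentre is set by the chiral diphosphine, which is expected to deliver the aryl group to the Re face of C2 and so give 2S.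

Step 11
Reactants: 17 (2S)-8-allyl-7-methoxy-5-(methoxymethoxy)-2-{2-(methoxymethoxy)-4-[(2-methylbut-3-en-2-yl)oxy]-5-vinylphenyl}chroman-4-one
Product: 19 (2S)-2-[2,2-dimethyl-7-(methoxymethoxy)-2H-chromen-6-yl]-7-methoxy-5-(methoxymethoxy)-8-(3-methylbut-2-en-1-yl)chroman-4-one, via 8-allyl chromene flavanone 18 (not isolated)
Conditions: second-generation Hoveyda–Grubbs catalyst RuCl2(H2IMes)(=CH-C6H4-2-OiPr) (5 mol%), 1,4-benzoquinone (10 mol%), CH2Cl2 (0.005 M), 35 °C; then 2-methyl-2-butene (large excess, about one fifth of the volume) and more catalyst (3 mol%), 35 °C, sealed vessel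
Reagents that add atoms: 2-methyl-2-butene CC=C(C)C
Why: The catalyst loads on the unhindered C5' vinyl group, and [2+2] cycloaddition/cycloreversion through a ruthenacyclobutane onto the neighbouring 1,1-dimethylallyl ether expels ethylene and forms C3''=C4''; once 2-methyl-2-butene is added, the same catalyst exchanges the terminal CH2 of the C8 allyl group for an isopropylidene unit with loss of propene. The closest known reaction types are ring-closing metathesis of 2-vinylaryl allyl ethers to 2H-chromenes and allyl-to-prenyl cross-metathesis with 2-methyl-2-butene, here run as one tandem operation. Ring D closes as a six-membered ring by ring-closing metathesis of a 1,7-diene, and the ring olefin is necessarily cis. No new stereocentre is formed, and C2 (S) should be untouched because the medium is neutral and aprotic. The step needs site selectivity among three terminal alkenes and ring closure ahead of chain transfer: the ortho arrangement on ring B and the gem-dimethyl group make only the six-membered closure intramolecular, high dilution and late addition of 2-methyl-2-butene keep the styrene from being capped before it cyclises, the quaternary carbon blocks homodimerisation of the ether olefin, and any dimer of the C8 allyl group is reopened by the excess 2-methyl-2-butene. 1,4-Benzoquinone suppresses Ru–H-mediated migration of the allyl double bond, and the chromene olefin of the product (cis, conjugated, next to a quaternary carbon) should not re-enter metathesis.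

Step 12
Reactants: 19 (2S)-2-[2,2-dimethyl-7-(methoxymethoxy)-2H-chromen-6-yl]-7-methoxy-5-(methoxymethoxy)-8-(3-methylbut-2-en-1-yl)chroman-4-one
Product: 21 maackiaflavanone A, via 2'-MOM ether 20 (not isolated)
Conditions: 3 M aq. HCl/MeOH/THF, 45 °C
Reagents that add atoms: none
Why: Acid-catalysed acetal methanolysis removes the chelation-activated C5 MOM group first and then the C2' MOM group; the chromene, the prenyl group (no free phenol ortho to it) and the C2 stereocentre should tolerate dilute acid at this temperature.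

**Compound list**

1 | 2',6'-dihydroxy-4'-methoxyacetophenone | CC(=O)c1c(O)cc(OC)cc1O | starting material
2 | 1-[2-(allyloxy)-6-hydroxy-4-methoxyphenyl]ethan-1-one | CC(=O)c1c(O)cc(OC)cc1OCC=C | intermediate
3 | 1-[2-(allyloxy)-4-methoxy-6-(methoxymethoxy)phenyl]ethan-1-one | CC(=O)c1c(OCOC)cc(OC)cc1OCC=C | intermediate
4 | 2-acetyl-6-allyl-5-methoxy-3-(methoxymethoxy)cyclohexa-2,4-dien-1-one (Claisen dienone, not isolated) | CC(=O)C1=C(OCOC)C=C(OC)C(CC=C)C1=O | intermediate
5 | 1-[3-allyl-2-hydroxy-4-methoxy-6-(methoxymethoxy)phenyl]ethan-1-one | CC(=O)c1c(OCOC)cc(OC)c(CC=C)c1O | intermediate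
6 | (E)-1-[3-allyl-2-hydroxy-4-methoxy-6-(methoxymethoxy)phenyl]-3-(dimethylamino)prop-2-en-1-one (enaminone, not isolated) | CN(C)/C=C/C(=O)c1c(OCOC)cc(OC)c(CC=C)c1O | intermediate
7 | 8-allyl-7-methoxy-5-(methoxymethoxy)-4H-chromen-4-one | COCOc1cc(OC)c(CC=C)c2occc(=O)c12 | intermediate
8 | 2-methylbut-3-en-2-ol | CC(C)(O)C=C | starting material
9 | tert-butyl (2-methylbut-3-en-2-yl) carbonate | CC(C)(C)OC(=O)OC(C)(C)C=C | intermediate
10 | 5-bromo-2,4-dihydroxybenzaldehyde | O=Cc1cc(Br)c(O)cc1O | starting material
11 | 5-bromo-2-hydroxy-4-(methoxymethoxy)benzaldehyde | O=Cc1cc(Br)c(OCOC)cc1O | intermediate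
12 | 5-bromo-4-(methoxymethoxy)-2-[(2-methylbut-3-en-2-yl)oxy]benzaldehyde | O=Cc1cc(Br)c(OCOC)cc1OC(C)(C)C=C | intermediate
13 | 1-bromo-2-(methoxymethoxy)-4-[(2-methylbut-3-en-2-yl)oxy]-5-vinylbenzene | C=Cc1cc(Br)c(OCOC)cc1OC(C)(C)C=C | intermediate
14 | [2-(methoxymethoxy)-4-[(2-methylbut-3-en-2-yl)oxy]-5-vinylphenyl]lithium (not isolated) | [Li]c1cc(C=C)c(OC(C)(C)C=C)cc1OCOC | intermediate
15 | lithium triisopropoxy[2-(methoxymethoxy)-4-[(2-methylbut-3-en-2-yl)oxy]-5-vinylphenyl]borate (not isolated) | [Li+].CC(C)O[B-](OC(C)C)(OC(C)C)c1cc(C=C)c(OC(C)(C)C=C)cc1OCOC | intermediate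
16 | [2-(methoxymethoxy)-4-[(2-methylbut-3-en-2-yl)oxy]-5-vinylphenyl]boronic acid | OB(O)c1cc(C=C)c(OC(C)(C)C=C)cc1OCOC | intermediate
17 | (2S)-8-allyl-7-methoxy-5-(methoxymethoxy)-2-{2-(methoxymethoxy)-4-[(2-methylbut-3-en-2-yl)oxy]-5-vinylphenyl}chroman-4-one | COCOc1cc(OC)c(CC=C)c2c1C(=O)C[C@@H](c1cc(C=C)c(OC(C)(C)C=C)cc1OCOC)O2 | intermediate
18 | (2S)-8-allyl-2-[2,2-dimethyl-7-(methoxymethoxy)-2H-chromen-6-yl]-7-methoxy-5-(methoxymethoxy)chroman-4-one (not isolated) | COCOc1cc(OC)c(CC=C)c2c1C(=O)C[C@@H](c1cc3C=CC(C)(C)Oc3cc1OCOC)O2 | intermediate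
19 | (2S)-2-[2,2-dimethyl-7-(methoxymethoxy)-2H-chromen-6-yl]-7-methoxy-5-(methoxymethoxy)-8-(3-methylbut-2-en-1-yl)chroman-4-one | COCOc1cc(OC)c(CC=C(C)C)c2c1C(=O)C[C@@H](c1cc3C=CC(C)(C)Oc3cc1OCOC)O2 | intermediate
20 | (2S)-2-[2,2-dimethyl-7-(methoxymethoxy)-2H-chromen-6-yl]-5-hydroxy-7-methoxy-8-(3-methylbut-2-en-1-yl)chroman-4-one (not isolated) | Oc1cc(OC)c(CC=C(C)C)c2c1C(=O)C[C@@H](c1cc3C=CC(C)(C)Oc3cc1OCOC)O2 | intermediate
21 | maackiaflavanone A, (2S)-5-hydroxy-2-(7-hydroxy-2,2-dimethyl-2H-chromen-6-yl)-7-methoxy-8-(3-methylbut-2-en-1-yl)chroman-4-one | COc1cc(O)c2c(c1CC=C(C)C)O[C@H](c1cc3c(cc1O)OC(C)(C)C=C3)CC2=O | target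

**Step count and risks**

Total step count: 12. Longest linear sequence: 7 steps (steps 1, 2, 3, 4, 10, 11, 12, or equally steps 6, 7, 8, 9, 10, 11, 12).

Steps most likely to fail:

Step 10. The ortho-alkoxy aryl group may transmetalate and insert slowly, so that protodeboronation of the electron-rich boronic acid or Heck-type arylation of the styrene competes, and facial selectivity may be poor. The fallback replaces the 1,4-addition by a chalcone route with kinetic resolution; it sets out from 13 (with 5) and comes back at 17. Bromine–lithium exchange on 13 (n-BuLi, THF, −78 °C) and formylation with DMF should give 2-(methoxymethoxy)-4-[(2-methylbut-3-en-2-yl)oxy]-5-vinylbenzaldehyde F1. Claisen–Schmidt condensation of it with acetophenone 5 (KOH, EtOH/H2O, rt) should give (E)-1-[3-allyl-2-hydroxy-4-methoxy-6-(methoxymethoxy)phenyl]-3-{2-(methoxymethoxy)-4-[(2-methylbut-3-en-2-yl)oxy]-5-vinylphenyl}prop-2-en-1-one F2. Buffered oxa-Michael ring closure (NaOAc, EtOH, 60 °C) should give racemic 8-allyl-7-methoxy-5-(methoxymethoxy)-2-{2-(methoxymethoxy)-4-[(2-methylbut-3-en-2-yl)oxy]-5-vinylphenyl}chroman-4-one F3. Kinetic resolution by Noyori-type asymmetric transfer hydrogenation (RuCl[(R,R)-TsDPEN](p-cymene), HCO2H/Et3N, EtOAc, rt, stopped near half conversion) is expected to reduce the 2R enantiomer to the separable cis alcohol (2R,4R)-8-allyl-7-methoxy-5-(methoxymethoxy)-2-{2-(methoxymethoxy)-4-[(2-methylbut-3-en-2-yl)oxy]-5-vinylphenyl}chroman-4-ol F4 and to leave 17.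

Step 11. Chain transfer at the styrene before ring closure, oligomerisation through the C8 allyl group, or migration of the allyl double bond (which would cost one carbon in the cross-metathesis) may spoil the tandem operation on the advanced tetraene. The fallback closes ring D on the small achiral fragment and separates the two metathesis events; it sets out from 13 and comes back at 18. Ring-closing metathesis of 13 (RuCl2(H2IMes)(=CH-C6H4-2-OiPr), CH2Cl2, 35 °C) should give 6-bromo-7-(methoxymethoxy)-2,2-dimethyl-2H-chromene F5. Bromine–lithium exchange with borate trapping as in step 9 should give [7-(methoxymethoxy)-2,2-dimethyl-2H-chromen-6-yl]boronic acid F6. Its 1,4-addition to chromone 7 under the conditions of step 10 should give 18, which is then isolated and carried through the cross-metathesis half of step 11 to 19.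

Step 7. The phenoxide may attack the unsubstituted allyl terminus, or zerovalent palladium may re-ionise the tertiary ether, and either process leads to the linear prenyl ether. The fallback builds the tertiary ether by propargylation and semi-hydrogenation; it sets out from 11 and comes back at 12. Copper-catalysed O-alkylation of 11 with 3-chloro-3-methylbut-1-yne (CuCl2 cat., DBU, MeCN, 0 °C) should give 5-bromo-4-(methoxymethoxy)-2-[(2-methylbut-3-yn-2-yl)oxy]benzaldehyde F7. Semi-hydrogenation (H2, Pd/CaCO3 poisoned with Pb(OAc)2, quinoline, EtOAc, rt) should then give 12.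

**Further compounds**

F1 | step 10 | 2-(methoxymethoxy)-4-[(2-methylbut-3-en-2-yl)oxy]-5-vinylbenzaldehyde | O=Cc1cc(C=C)c(OC(C)(C)C=C)cc1OCOC
F2 | step 10 | (E)-1-[3-allyl-2-hydroxy-4-methoxy-6-(methoxymethoxy)phenyl]-3-{2-(methoxymethoxy)-4-[(2-methylbut-3-en-2-yl)oxy]-5-vinylphenyl}prop-2-en-1-one | COCOc1cc(OC)c(CC=C)c(O)c1C(=O)/C=C/c1cc(C=C)c(OC(C)(C)C=C)cc1OCOC
F3 | step 10 | racemic 8-allyl-7-methoxy-5-(methoxymethoxy)-2-{2-(methoxymethoxy)-4-[(2-methylbut-3-en-2-yl)oxy]-5-vinylphenyl}chroman-4-one | COCOc1cc(OC)c(CC=C)c2c1C(=O)CC(c1cc(C=C)c(OC(C)(C)C=C)cc1OCOC)O2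
F4 | step 10 | (2R,4R)-8-allyl-7-methoxy-5-(methoxymethoxy)-2-{2-(methoxymethoxy)-4-[(2-methylbut-3-en-2-yl)oxy]-5-vinylphenyl}chroman-4-ol | COCOc1cc(OC)c(CC=C)c2c1[C@H](O)C[C@H](c1cc(C=C)c(OC(C)(C)C=C)cc1OCOC)O2
F5 | step 11 | 6-bromo-7-(methoxymethoxy)-2,2-dimethyl-2H-chromene | COCOc1cc2OC(C)(C)C=Cc2cc1Br
F6 | step 11 | [7-(methoxymethoxy)-2,2-dimethyl-2H-chromen-6-yl]boronic acid | COCOc1cc2OC(C)(C)C=Cc2cc1B(O)O
F7 | step 7 | 5-bromo-4-(methoxymethoxy)-2-[(2-methylbut-3-yn-2-yl)oxy]benzaldehyde | O=Cc1cc(Br)c(OCOC)cc1OC(C)(C)C#C
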